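**Plan**
- The ketone carbon is bonded only to C6 of the chromene benzene ring (ring A) and to the CH2CH2 tether that ends in the phenol ring (ring B). Both of its C–C bonds are therefore cut at once and the carbon is traced back to CO. This leaves a 6-iodochromene and a B-(2-arylethyl)-9-BBN.
- Further cuts are C8–CH2 of the prenyl group (aromatic Claisen shift from a 7-O-(1,1-dimethylallyl) ether), O1–C2 and C4–C4a of the pyran ring (resorcinol plus prenal), and finally C–I.
- Forward: resorcinol is iodinated and the pyran ring is closed on 4-iodoresorcinol. The iodine blocks C6, so the Claisen shift can end only at C8, and the same iodine then serves as the coupling handle.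
- Ring B and its two-carbon tether are joined last, through CO, and one fluoride step frees both phenols.
- Stereochemistry: the target has no stereocentre. C3=C4 is cis by ring constraint and the prenyl alkene carries two equal methyl groups, so nothing has to be controlled.

Key step: step 10

Remark: borane 15 is made in a separate flask and transferred as its THF solution, so it is treated as the product of its own step.

Step 1
Reactants: 1 resorcinol
Product: 2 4-iodoresorcinol (4-iodobenzene-1,3-diol)
Conditions: ICl (1.0 equiv), Et2O, 0 °C to rt
Reagents that add atoms: iodine monochloride, ClI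
Why: Electrophilic aromatic iodination, in which neutral resorcinol in ether should be attacked at the less crowded C4 (ortho to one hydroxyl, para to the other) rather than between the oxygens, with one equivalent of reagent holding the reaction at the mono-iodide.

Step 2
Reactants: 2 4-iodoresorcinol; 3 3-methylbut-2-enal (prenal)
Product: 5 6-iodo-2,2-dimethyl-2H-chromen-7-ol, via o-quinone methide 4 (not isolated)
Conditions: 3 (1.1 equiv, slow addition), ethylenediammonium diacetate (20 mol %), toluene, reflux, Dean–Stark
Reagents that add atoms: none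
Why: Formal [3+3] chromene annulation of a resorcinol with an enal (Knoevenagel-type C-alkylation, dehydration to 4, oxa-6π electrocyclisation), in which the free carbon para to the iodine-flanked hydroxyl is less crowded than the carbon between the two oxygens, so the linear 7-hydroxy isomer should prevail.

Step 3
Reactants: 5 6-iodo-2,2-dimethyl-2H-chromen-7-ol; 6 3-chloro-3-methylbut-1-yne
Product: 7 6-iodo-2,2-dimethyl-7-(2-methylbut-3-yn-2-yloxy)-2H-chromene
Conditions: DBU (1.3 equiv), CuCl2·2H2O (1 mol %), MeCN, 0 °C
Reagents that add atoms: none
Why: Copper-catalysed O-alkylation of a phenol with a tertiary propargylic chloride, in which the copper acetylide ionises to a stabilised cation that the phenoxide captures at the tertiary carbon, and at 0 °C neither the aryl iodide nor the heat-sensitive aryl propargyl ether should react further.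

Step 4
Reactants: 7 6-iodo-2,2-dimethyl-7-(2-methylbut-3-yn-2-yloxy)-2H-chromene
Product: 8 6-iodo-2,2-dimethyl-7-(2-methylbut-3-en-2-yloxy)-2H-chromene
Conditions: H2 (1 atm, stopped after 1 equiv), Pd/CaCO3–Pb(OAc)2 (Lindlar catalyst), quinoline, EtOAc, rt
Reagents that add atoms: none
Why: Lindlar semihydrogenation, in which the terminal alkyne binds the poisoned palladium surface far more strongly than the cis-disubstituted chromene alkene, and without added base and with quinoline present the C–I bond should escape hydrogenolysis.

Step 5
Reactants: 8 6-iodo-2,2-dimethyl-7-(2-methylbut-3-en-2-yloxy)-2H-chromene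
Product: 10 6-iodo-2,2-dimethyl-8-(3-methylbut-2-enyl)-2H-chromen-7-ol, via cyclohexadienone 9 (not isolated)
Conditions: PhNEt2, 140 °C
Reagents that add atoms: none
Why: Aromatic Claisen rearrangement, in which the [3,3] shift inverts the 1,1-dimethylallyl unit into a prenyl group, iodine occupies C6 so only the C8 dienone 9 can tautomerise to a phenol, and the basic solvent suppresses acid-induced closure of the o-prenylphenol to a chroman.

Step 6
Reactants: 10 6-iodo-2,2-dimethyl-8-(3-methylbut-2-enyl)-2H-chromen-7-ol
Product: 11 tert-butyl-[6-iodo-2,2-dimethyl-8-(3-methylbut-2-enyl)-2H-chromen-7-yl]oxy-dimethylsilane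
Conditions: TBSCl (1.5 equiv), imidazole (3 equiv), DMF, rt to 40 °C
Reagents that add atoms: tert-butyldimethylsilyl chloride, CC(C)(C)[Si](C)(C)Cl
Why: Imidazole-promoted silylation of a phenol, in which the flanking iodine and CH2 group slow the reaction but should not stop it, and the mildly basic medium leaves the prenyl and chromene alkenes untouched.

Step 7
Reactants: 12 4-acetoxystyrene
Product: 13 4-vinylphenol
Conditions: K2CO3 (10 mol %), MeOH, 0 °C to rt; used crude and cold
Reagents that add atoms: none
Why: Base-catalysed transesterification of an aryl acetate with methanol, mild enough to free the phenol without starting polymerisation of the styrene if the product is carried on at once.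

Step 8
Reactants: 13 4-vinylphenol
Product: 14 tert-butyl-(4-ethenylphenoxy)-dimethylsilane
Conditions: TBSCl (1.1 equiv), imidazole (2 equiv), CH2Cl2, 0 °C to rt
Reagents that add atoms: tert-butyldimethylsilyl chloride, CC(C)(C)[Si](C)(C)Cl
Why: Standard silylation of an unhindered phenol, which also turns the labile vinylphenol into a storable styrene.

Step 9
Reactants: 14 tert-butyl-(4-ethenylphenoxy)-dimethylsilane
Product: 15 9-[2-[4-(tert-butyldimethylsilyloxy)phenyl]ethyl]-9-borabicyclo[3.3.1]nonane
Conditions: 9-BBN-H (0.95 equiv, 0.5 M in THF), 0 °C to rt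
Reagents that add atoms: 9-borabicyclo[3.3.1]nonane, B1C2CCCC1CCC2
Why: Anti-Markovnikov hydroboration, in which the bulky borane places boron on the terminal carbon of the electron-rich styrene, and the slight deficit of borane leaves no B–H bond that could attack the alkenes of 11 in the next step.

Step 10
Reactants: 11 tert-butyl-[6-iodo-2,2-dimethyl-8-(3-methylbut-2-enyl)-2H-chromen-7-yl]oxy-dimethylsilane; 15 9-[2-[4-(tert-butyldimethylsilyloxy)phenyl]ethyl]-9-borabicyclo[3.3.1]nonane (1.3 equiv); 16 carbon monoxide
Product: 17 1-[7-(tert-butyldimethylsilyloxy)-2,2-dimethyl-8-(3-methylbut-2-enyl)-2H-chromen-6-yl]-3-[4-(tert-butyldimethylsilyloxy)phenyl]propan-1-one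
Conditions: CO (1–3 atm), Pd(PPh3)4 (5 mol %), anhydrous powdered K3PO4 (3 equiv), toluene–THF, rt to 50 °C
Reagents that add atoms: none
Why: This is a carbonylative Suzuki–Miyaura coupling of an aryl iodide with a B-alkyl-9-BBN, a known three-component ketone synthesis: the C6–I bond adds oxidatively to zerovalent palladium, CO inserts into the aryl–palladium bond to give an aroyl complex of divalent palladium, the phosphate-activated borate transfers its primary alkyl group, and reductive elimination releases 17. No ring is closed and no stereocentre is formed. The selectivity needed is CO insertion ahead of transmetalation, because the reverse order gives direct aryl–alkyl coupling; here the aryl group carries oxygen donors ortho (C7) and para (C8a) to C6 and migrates readily to CO, the neighbouring silyloxy group hinders the approach of the bulky borate, and the sparingly soluble K3PO4 keeps the borate concentration low. The aroyl(alkyl)palladium intermediate should eliminate reductively faster than it loses a β-hydride, as is usual for acyl complexes. The iodine fixes the site and the hydroboration has fixed the two-carbon tether, while the prenyl group (meta to C6) and the chromene alkene are too remote for a Heck-type closure. Anhydrous conditions keep both aryl silyl ethers in place, so no phenoxide is available to trap the aroyl complex as an ester.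

Step 11
Reactants: 17 1-[7-(tert-butyldimethylsilyloxy)-2,2-dimethyl-8-(3-methylbut-2-enyl)-2H-chromen-6-yl]-3-[4-(tert-butyldimethylsilyloxy)phenyl]propan-1-one
Product: 18 1-[7-hydroxy-2,2-dimethyl-8-(3-methylbut-2-enyl)-2H-chromen-6-yl]-3-(4-hydroxyphenyl)propan-1-one (target)
Conditions: Bu4NF (2.5 equiv), AcOH (2.5 equiv), THF, 0 °C
Reagents that add atoms: none
Why: Fluoride-induced cleavage of aryl silyl ethers driven by the strong Si–F bond, in which acetic acid buffers the phenoxides and no strong acid is present that could close the o-prenylphenol to a chroman or attack the chromene.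

**Compound list**
1 | resorcinol | Oc1cccc(O)c1 | starting material
2 | 4-iodoresorcinol | Oc1ccc(I)c(O)c1 | intermediate
3 | 3-methylbut-2-enal (prenal) | CC(C)=CC=O | starting material
4 | 3-hydroxy-4-iodo-6-(3-methylbut-2-enylidene)cyclohexa-2,4-dien-1-one (o-quinone methide, exocyclic alkene geometry not fixed) | CC(C)=CC=C1C=C(I)C(O)=CC1=O | intermediate
5 | 6-iodo-2,2-dimethyl-2H-chromen-7-ol | CC1(C)C=Cc2cc(I)c(O)cc2O1 | intermediate
6 | 3-chloro-3-methylbut-1-yne | C#CC(C)(C)Cl | starting material
7 | 6-iodo-2,2-dimethyl-7-(2-methylbut-3-yn-2-yloxy)-2H-chromene | C#CC(C)(C)Oc1cc2OC(C)(C)C=Cc2cc1I | intermediate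
8 | 6-iodo-2,2-dimethyl-7-(2-methylbut-3-en-2-yloxy)-2H-chromene | C=CC(C)(C)Oc1cc2OC(C)(C)C=Cc2cc1I | intermediate
9 | 6-iodo-2,2-dimethyl-8-(3-methylbut-2-enyl)-8H-chromen-7-one (Claisen dienone, racemic at the transient C8 centre) | CC(C)=CCC1C(=O)C(I)=CC2=C1OC(C)(C)C=C2 | intermediate
10 | 6-iodo-2,2-dimethyl-8-(3-methylbut-2-enyl)-2H-chromen-7-ol | CC(C)=CCc1c(O)c(I)cc2c1OC(C)(C)C=C2 | intermediate
11 | tert-butyl-[6-iodo-2,2-dimethyl-8-(3-methylbut-2-enyl)-2H-chromen-7-yl]oxy-dimethylsilane | CC(C)=CCc1c(O[Si](C)(C)C(C)(C)C)c(I)cc2c1OC(C)(C)C=C2 | intermediate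
12 | 4-acetoxystyrene | CC(=O)Oc1ccc(C=C)cc1 | starting material
13 | 4-vinylphenol | Oc1ccc(C=C)cc1 | intermediate
14 | tert-butyl-(4-ethenylphenoxy)-dimethylsilane | CC(C)(C)[Si](C)(C)Oc1ccc(C=C)cc1 | intermediate
15 | 9-[2-[4-(tert-butyldimethylsilyloxy)phenyl]ethyl]-9-borabicyclo[3.3.1]nonane | CC(C)(C)[Si](C)(C)Oc1ccc(CCB2C3CCCC2CCC3)cc1 | intermediate
16 | carbon monoxide | [C-]#[O+] | starting material
17 | 1-[7-(tert-butyldimethylsilyloxy)-2,2-dimethyl-8-(3-methylbut-2-enyl)-2H-chromen-6-yl]-3-[4-(tert-butyldimethylsilyloxy)phenyl]propan-1-one | CC(C)=CCc1c(O[Si](C)(C)C(C)(C)C)c(C(=O)CCc2ccc(O[Si](C)(C)C(C)(C)C)cc2)cc2c1OC(C)(C)C=C2 | intermediate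
18 | 1-[7-hydroxy-2,2-dimethyl-8-(3-methylbut-2-enyl)-2H-chromen-6-yl]-3-(4-hydroxyphenyl)propan-1-one | CC(C)=CCc1c(O)c(C(=O)CCc2ccc(O)cc2)cc2c1OC(C)(C)C=C2 | target

Total step count: 11. Longest linear sequence: 8 (steps 1–6, 10, 11). The ring B branch (steps 7–9) joins at step 10.

**Steps most likely to fail**

(a) Step 10.
- What may go wrong: transmetalation may outrun CO insertion, so the carbonyl carbon is left out. Oxidative addition next to the bulky silyl ether may be sluggish. The base may strip the aryl silyl ethers.
- Fallback: polar acylation replaces catalysis. It sets out from 11 and returns at 17.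
- Commercial methyl 3-(4-hydroxyphenyl)propanoate is silylated (TBSCl, imidazole, DMF) to methyl 3-[4-(tert-butyldimethylsilyloxy)phenyl]propanoate F1.
- Treatment of F1 with MeNH(OMe)·HCl and iPrMgCl (THF, −20 °C) gives the Weinreb amide 3-[4-(tert-butyldimethylsilyloxy)phenyl]-N-methoxy-N-methylpropanamide F2.
- Iodide 11 undergoes iodine–magnesium exchange with iPrMgCl·LiCl (THF, −15 to 0 °C) to [7-(tert-butyldimethylsilyloxy)-2,2-dimethyl-8-(3-methylbut-2-enyl)-2H-chromen-6-yl]magnesium chloride F3.
- F3 is acylated by F2 and gives 17 on aqueous NH4Cl quench. Magnesium rather than lithium is chosen so that the ortho silyl group does not migrate from oxygen to carbon.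

(b) Step 2.
- What may go wrong: C-alkylation may occur at the carbon between the two hydroxyls. A second annulation may take place on the remaining hydroxyl. The electron-rich iodoarene may lose iodine by protodeiodination during prolonged heating.
- Fallback: the order of ring closure and halogenation is reversed. It sets out from 1 (with 3) and returns at 5.
- Resorcinol and prenal are condensed under the same amine-salt catalysis. The reaction passes through 3-hydroxy-6-(3-methylbut-2-enylidene)cyclohexa-2,4-dien-1-one F4 and gives 2,2-dimethyl-2H-chromen-7-ol F5.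
- F5 is then iodinated with N-iodosuccinimide and catalytic CF3CO2H (MeCN, −20 °C) at C6. This position is para to O1, ortho to the hydroxyl and less crowded than C8. The low temperature spares the chromene alkene.

(c) Step 4.
- What may go wrong: hydrogenolysis of the carbon–iodine bond, poisoning of the catalyst by released iodide, or over-reduction of the new vinyl group or the chromene alkene.
- Fallback: direct C-prenylation replaces the ether, hydrogenation and Claisen sequence. It sets out from 5 and returns at 10, bypassing 7 and 8.
- Compound 5 is deprotonated with NaH in toluene to the suspended sodium 6-iodo-2,2-dimethyl-2H-chromen-7-olate F6.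
- In this non-polar medium F6 should be alkylated by 1-bromo-3-methylbut-2-ene mainly on carbon, at the only free ortho position C8. Any O-prenyl ether formed is separated.

**Further compounds**
F1 | step 10 | methyl 3-[4-(tert-butyldimethylsilyloxy)phenyl]propanoate | COC(=O)CCc1ccc(O[Si](C)(C)C(C)(C)C)cc1
F2 | step 10 | 3-[4-(tert-butyldimethylsilyloxy)phenyl]-N-methoxy-N-methylpropanamide | CON(C)C(=O)CCc1ccc(O[Si](C)(C)C(C)(C)C)cc1
F3 | step 10 | [7-(tert-butyldimethylsilyloxy)-2,2-dimethyl-8-(3-methylbut-2-enyl)-2H-chromen-6-yl]magnesium chloride | CC(C)=CCc1c(O[Si](C)(C)C(C)(C)C)c([Mg]Cl)cc2c1OC(C)(C)C=C2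
F4 | step 2 | 3-hydroxy-6-(3-methylbut-2-enylidene)cyclohexa-2,4-dien-1-one | CC(C)=CC=C1C=CC(O)=CC1=O
F5 | step 2 | 2,2-dimethyl-2H-chromen-7-ol | CC1(C)C=Cc2ccc(O)cc2O1
F6 | step 4 | sodium 6-iodo-2,2-dimethyl-2H-chromen-7-olate | [Na+].[O-]c1cc2OC(C)(C)C=Cc2cc1I
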